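## Retrosynthetic overview

1. The target is a dihydrochalcone whose phloroglucinol ring carbon C3' is bonded to C1 of a (1R,2S,3R)-1,4-bis(4-hydroxyphenyl)-2,3-dimethylbutyl chain; the one strategic disconnection is C3'–C1 (arene C–H plus benzylic cation).
2. Enabling feature: chain C1 and C4 each carry a 4-hydroxyphenyl ring and C2/C3 carry methyl groups in the C2-symmetric (threo) relationship, so the chain is a ring-opened all-trans 1,2-diaryl-3,4-dimethylcyclobutane. Protonolysis of the ring bond between the two aryl-bearing carbons (strain release, push from the para-OH) makes the C1 cation and the C4 CH2 in one event, and the C2 axis makes both senses of cleavage identical.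
3. Final step: this cyclobutane bisphenol plus 2',4',6'-trihydroxy-4-methoxydihydrochalcone under acid in HFIP, a ring-opening hydroarylation that should give the unprotected target directly and set C1 under control of C2.
4. The cyclobutane is the head-to-head radical-cation [2+2] dimer of (E)-anethole, resolved and then O-demethylated; the dihydrochalcone comes from Friedel–Crafts acylation of phloroglucinol.
5. Ring events: the cyclobutane is the only ring formed (step 1) and it is opened again in step 5; all aromatic rings are bought.

Key step: step 5

Remark: a racemate is given by the SMILES of one enantiomer and the prefix rac in its name. Chain locants C1–C4 of the butyl unit run from the carbon on the phloroglucinol ring to the benzylic CH2. In the cyclobutanes C1 and C2 carry the aryl rings and C3 and C4 the methyl groups (C4 next to C1).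

Remark: in step 5 the acid is charged in a stoichiometric amount and neutralised on work-up. The chelated aryl ketone of 7, present in excess, is a Brønsted base and would buffer a catalytic charge below the acidity that protonation of a cyclobutane σ-bond needs.

## Route

Step 1
Reactants: 1 (E)-anethole, 1-methoxy-4-[(1E)-prop-1-en-1-yl]benzene (two molecules)
Product: 2 rac-1,1'-[(1R,2R,3S,4S)-3,4-dimethylcyclobutane-1,2-diyl]bis(4-methoxybenzene) (all-trans head-to-head dimer)
Conditions: PhI(OAc)2 (5 mol %), (CF3)2CHOH, 0 °C to rt
Reagents that add atoms: none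
Why: Hole-catalysed radical-cation [2+2] cyclodimerisation of an electron-rich β-methylstyrene, started by single-electron oxidation with the iodane in the radical-cation-stabilising solvent: the two β-carbons join first (head-to-head), ring closure and back electron transfer give the cyclobutane, and both alkenes keep their E geometry while the new ring bonds form anti, so the all-trans isomer should result as a racemate.

Step 2
Reactants: 2 rac-1,1'-[(1R,2R,3S,4S)-3,4-dimethylcyclobutane-1,2-diyl]bis(4-methoxybenzene)
Product: 3 1,1'-[(1R,2R,3S,4S)-3,4-dimethylcyclobutane-1,2-diyl]bis(4-methoxybenzene)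
Conditions: preparative chiral SFC, cellulose tris(3,5-dimethylphenylcarbamate) stationary phase, CO2/i-PrOH
Reagents that add atoms: none
Why: Resolution of a racemate by chromatography on a chiral stationary phase, which should separate the rigid C2-symmetric diaryl enantiomers without touching any bond; the (1R,2R,3S,4S) fraction is to be identified by comparison of measured and calculated circular dichroism or by X-ray crystallography with anomalous dispersion before it is carried on.

Step 3
Reactants: 3 1,1'-[(1R,2R,3S,4S)-3,4-dimethylcyclobutane-1,2-diyl]bis(4-methoxybenzene)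
Product: 4 4,4'-[(1R,2R,3S,4S)-3,4-dimethylcyclobutane-1,2-diyl]diphenol
Conditions: BBr3 (3 equiv), CH2Cl2, −78 to 0 °C; then aq NaHCO3
Reagents that add atoms: none
Why: Lewis-acid cleavage of aryl methyl ethers (BBr3 O-demethylation), run cold and quenched with base so that the strained electron-rich ring is not opened; the four stereocentres are not touched.

Step 4
Reactants: 5 phloroglucinol, benzene-1,3,5-triol; 6 3-(4-methoxyphenyl)propanoyl chloride
Product: 7 3-(4-methoxyphenyl)-1-(2,4,6-trihydroxyphenyl)propan-1-one
Conditions: AlCl3 (4 equiv), CH2Cl2/MeNO2, 0 °C to rt, 1.5-fold excess of 5; then aq HCl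
Reagents that add atoms: none
Why: Friedel–Crafts C-acylation of phloroglucinol, in which the first acyl group deactivates the ring and is held in a chelate with the ortho OH so that mono-acylation should dominate; no stereocentre is formed.

Step 5
Reactants: 4 4,4'-[(1R,2R,3S,4S)-3,4-dimethylcyclobutane-1,2-diyl]diphenol; 7 3-(4-methoxyphenyl)-1-(2,4,6-trihydroxyphenyl)propan-1-one
Product: 9 1-{2,4,6-trihydroxy-3-[(1R,2S,3R)-1,4-bis(4-hydroxyphenyl)-2,3-dimethylbutyl]phenyl}-3-(4-methoxyphenyl)propan-1-one, via O-protonated para-quinone methide 8 (not isolated)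
Conditions: CF3SO3H (1.2 equiv), (CF3)2CHOH, 0 °C to rt, slow addition of 4 to a 2.5-fold excess of 7; then aq NaHCO3
Reagents that add atoms: none
Why: Proposed new method: in the strongly ionising, weakly nucleophilic solvent the acid should protonate the electron-rich bis-benzylic C1–C2 σ-bond of 4 at C2 while the para-OH of the C1 aryl ring pushes, so that the bond heterolyses with release of about 26 kcal/mol of ring strain (a driving force close to that of protonating a styrene π-bond) to give the O-protonated quinone methide 8, in which old ring C2 is the benzylic CH2; the free C3' position of 7 then adds to the cationic carbon (Friedel–Crafts 1,6-addition) and rearomatisation returns the proton and gives 9, which holds every atom of 4 and 7. The closest known reaction type is the CF3SO3H/HFIP ring-opening hydroarylation of arylcyclopropanes to 1,1-diarylalkanes, together with the Lewis-acid Friedel–Crafts ring opening of donor–acceptor cyclobutanes; the new element is a donor-only cyclobutane whose cleaved bond is flanked by two 4-hydroxyphenyl groups. No ring is closed, and the cyclobutane is the only ring opened. Ring carbons C4 and C3 are not touched and become chain C2 (S) and C3 (R); the new stereocentre C1 (R) is controlled by chain C2, because in the cation the C2–H bond eclipses the exocyclic C=C (allylic 1,3-strain) and 7 attacks the face anti to the large C3 branch and syn to the C2 methyl, and an SN2-like opening with inversion at ring C1 of the all-trans ring would give the same isomer. The step needs bond selectivity (C1–C2, not C1–C4, C2–C3 or C3–C4), which should follow because only this bond is conjugated with two aryl rings and is the longest in the ring, while the C2 axis makes both senses of its cleavage identical; it also needs C- over O-alkylation and mono- over bis-alkylation of 7, which the reversibility of O-alkylation under acid, the two equivalent CH positions of 7 and its use in excess should secure. Cyclisation of the cation onto the second phenol ring should be slow because the only reachable position is meta to its OH.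

## Compound list

1 | (E)-anethole, 1-methoxy-4-[(1E)-prop-1-en-1-yl]benzene | COc1ccc(/C=C/C)cc1 | starting material
2 | rac-1,1'-[(1R,2R,3S,4S)-3,4-dimethylcyclobutane-1,2-diyl]bis(4-methoxybenzene) | C[C@H]1[C@H](C)[C@@H](c2ccc(OC)cc2)[C@@H]1c1ccc(OC)cc1 | intermediate
3 | 1,1'-[(1R,2R,3S,4S)-3,4-dimethylcyclobutane-1,2-diyl]bis(4-methoxybenzene) | C[C@H]1[C@H](C)[C@@H](c2ccc(OC)cc2)[C@@H]1c1ccc(OC)cc1 | intermediate
4 | 4,4'-[(1R,2R,3S,4S)-3,4-dimethylcyclobutane-1,2-diyl]diphenol | C[C@H]1[C@H](C)[C@@H](c2ccc(O)cc2)[C@@H]1c1ccc(O)cc1 | intermediate
5 | phloroglucinol, benzene-1,3,5-triol | Oc1cc(O)cc(O)c1 | starting material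
6 | 3-(4-methoxyphenyl)propanoyl chloride | COc1ccc(CCC(Cl)=O)cc1 | starting material
7 | 3-(4-methoxyphenyl)-1-(2,4,6-trihydroxyphenyl)propan-1-one | COc1ccc(CCC(=O)c2c(O)cc(O)cc2O)cc1 | intermediate
8 | 4-[(2S,3R)-4-(4-hydroxyphenyl)-2,3-dimethylbutylidene]cyclohexa-2,5-dien-1-one (para-quinone methide, present as its O-protonated form, the 4-hydroxybenzylic cation) | O=C1C=CC(=C[C@@H](C)[C@H](C)Cc2ccc(O)cc2)C=C1 | intermediate
9 | 1-{2,4,6-trihydroxy-3-[(1R,2S,3R)-1,4-bis(4-hydroxyphenyl)-2,3-dimethylbutyl]phenyl}-3-(4-methoxyphenyl)propan-1-one | COc1ccc(CCC(=O)c2c(O)cc(O)c([C@@H](c3ccc(O)cc3)[C@@H](C)[C@H](C)Cc3ccc(O)cc3)c2O)cc1 | target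

## Step count and risks

Total steps: 5. Longest linear sequence: 4 steps (steps 1, 2, 3 and 5).

Steps most likely to fail:

1. Step 5. Protonation of the cyclobutane σ-bond may be too slow at a temperature at which the product survives, so that arene protonation, oligomerisation of 4 through its own phenol rings or cleavage of the wrong ring bond take over. Reversible loss of the C2 proton from the cation (styrene formation and re-protonation) or reversible Friedel–Crafts bond formation could also erode the configuration at C2 and C1. Fallback, by known reactions, sets out from 3 and returns at 9. Reductive cleavage of the bis-benzylic ring bond with Li in NH3(l)/THF at −78 °C (NH4Cl quench) should give 1,1'-[(2R,3R)-2,3-dimethylbutane-1,4-diyl]bis(4-methoxybenzene) F1. BBr3 in CH2Cl2 should then give 4,4'-[(2R,3R)-2,3-dimethylbutane-1,4-diyl]diphenol F2. Benzylic dehydrogenation with DDQ (1 equiv) in MeOH/CH2Cl2, the quinone methide being captured by the solvent, should give 4-[(2S,3R)-4-(4-hydroxyphenyl)-1-methoxy-2,3-dimethylbutyl]phenol F3 as both C1 epimers; either benzylic CH2 of the C2-symmetric F2 leads to the same compound. F3 and 7 with (PhO)2P(O)OH (10 mol %) in CH2Cl2 at 0 °C should lose methanol to the same intermediate 8, which 7 traps to give 9.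

2. Step 2. The two enantiomers of the non-polar diether may not separate on the stationary phase at a useful loading. Fallback sets out from 2 and returns at 4, moving the resolution to covalent diastereomers. BBr3 demethylation of 2 should give rac-4,4'-[(1R,2R,3S,4S)-3,4-dimethylcyclobutane-1,2-diyl]diphenol F4. (S)-1-Phenylethyl isocyanate (C[C@H](N=C=O)c1ccccc1, 2.2 equiv, Et3N cat., CH2Cl2) should give two diastereomers, [(1R,2R,3S,4S)-3,4-dimethylcyclobutane-1,2-diyl]di(4,1-phenylene) bis{N-[(1S)-1-phenylethyl]carbamate} F5 and [(1S,2S,3R,4R)-3,4-dimethylcyclobutane-1,2-diyl]di(4,1-phenylene) bis{N-[(1S)-1-phenylethyl]carbamate} F6, to be separated by crystallisation or silica chromatography. K2CO3 in MeOH should cleave F5 to 4.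

3. Step 4. Over-acylation, O-acylation and partial cleavage of the aryl methyl ether by AlCl3 may compete with the single C-acylation. Fallback sets out from 5 and returns at 7 by a Houben–Hoesch reaction. Phloroglucinol 5 and 3-(4-methoxyphenyl)propanenitrile (COc1ccc(CCC#N)cc1) with ZnCl2 and HCl gas in Et2O at 0 °C should give 3-(4-methoxyphenyl)-1-(2,4,6-trihydroxyphenyl)propan-1-iminium chloride F7, which precipitates and cannot react a second time. Hydrolysis in water at reflux should give 7.

## Further compounds

F1 | step 5 | 1,1'-[(2R,3R)-2,3-dimethylbutane-1,4-diyl]bis(4-methoxybenzene) | COc1ccc(C[C@@H](C)[C@H](C)Cc2ccc(OC)cc2)cc1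
F2 | step 5 | 4,4'-[(2R,3R)-2,3-dimethylbutane-1,4-diyl]diphenol | Oc1ccc(C[C@@H](C)[C@H](C)Cc2ccc(O)cc2)cc1
F3 | step 5 | 4-[(2S,3R)-4-(4-hydroxyphenyl)-1-methoxy-2,3-dimethylbutyl]phenol (both C1 epimers) | COC(c1ccc(O)cc1)[C@@H](C)[C@H](C)Cc1ccc(O)cc1
F4 | step 2 | rac-4,4'-[(1R,2R,3S,4S)-3,4-dimethylcyclobutane-1,2-diyl]diphenol | C[C@H]1[C@H](C)[C@@H](c2ccc(O)cc2)[C@@H]1c1ccc(O)cc1
F5 | step 2 | [(1R,2R,3S,4S)-3,4-dimethylcyclobutane-1,2-diyl]di(4,1-phenylene) bis{N-[(1S)-1-phenylethyl]carbamate} | C[C@H]1[C@H](C)[C@@H](c2ccc(OC(=O)N[C@@H](C)c3ccccc3)cc2)[C@@H]1c1ccc(OC(=O)N[C@@H](C)c2ccccc2)cc1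
F6 | step 2 | [(1S,2S,3R,4R)-3,4-dimethylcyclobutane-1,2-diyl]di(4,1-phenylene) bis{N-[(1S)-1-phenylethyl]carbamate} | C[C@@H]1[C@@H](C)[C@H](c2ccc(OC(=O)N[C@@H](C)c3ccccc3)cc2)[C@H]1c1ccc(OC(=O)N[C@@H](C)c2ccccc2)cc1
F7 | step 4 | 3-(4-methoxyphenyl)-1-(2,4,6-trihydroxyphenyl)propan-1-iminium chloride | COc1ccc(CCC(=[NH2+])c2c(O)cc(O)cc2O)cc1.[Cl-]
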